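**Assumption:** the target has no stereocentre, so the constitution alone defines it; hydroxyquinone rings are drawn in the tautomer of the given SMILES. This route has not been run; the yields and selectivities stated are expectations.

## Retrosynthetic overview
1. Target 9 ⇐ leuco heptaacetate 7 (deacetylation, air oxidation) ⇐ Thiele–Winter acetoxylation of bis-quinone 6, which puts the last ring oxygen next to the chain in both rings.
2. 6 ⇐ mono-O-methylation of the symmetric bis(hydroxyquinone) 5 ⇐ oxidation of bis-resorcinol 4 (tailoring after ring formation: ring hydroxylation, then O-methylation).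
3. 4 ⇐ two-directional polyketide-type aldol cycloaromatisation of hexaketone 3 ⇐ dimethyl hexadecanedioate 1 (C16 "starter") + 2 × 3-methylpentane-2,4-dione 2.
4. Ring order: both benzene rings form at the same time in step 1; there are no other rings.

## Route

Step 1
Reactants: 1 dimethyl hexadecanedioate; 2 3-methylpentane-2,4-dione (5 equiv)
Product: 4 5,5'-(tetradecane-1,14-diyl)bis(2-methylbenzene-1,3-diol), via hexaketone 3 (not isolated)
Conditions: LDA (10 equiv), THF, 0 °C; add 1, 0 °C → rt; then degassed 4 M aq KOH/MeOH, rt → 40 °C, Ar; aq HCl work-up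
Reagents that add atoms: none
Why: Proposed new method: the dilithio dianion of 2 is acylated at its terminal CH3 by both ester groups of 1 (Hauser–Harris γ-acylation of β-diketone dianions) to give the bis-2,4,6-triketone 3, and in strong aqueous alkali each triketone closes by intramolecular aldol condensation of the terminal CH3 onto the chain ketone and aromatises by loss of water, the closest known reaction being Collie's diacetylacetone → orcinol cyclisation; the opposite closure (chain α-CH2 onto the acetyl C=O) needs a secondary carbanion to attack an α-branched ketone and would give a crowded pentasubstituted arene, so it should be the minor path; no stereocentre is formed.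

Step 2
Reactants: 4 5,5'-(tetradecane-1,14-diyl)bis(2-methylbenzene-1,3-diol)
Product: 5 6,6'-(tetradecane-1,14-diyl)bis(2-hydroxy-3-methylcyclohexa-2,5-diene-1,4-dione)
Conditions: Fremy's salt (5 equiv), KH2PO4 buffer, H2O/THF, 0 °C → rt
Reagents that add atoms: Fremy's salt (potassium nitrosodisulfonate), [K+].[K+].[O]N(S(=O)(=O)[O-])S(=O)(=O)[O-]
Why: Teuber oxidation: each resorcinol ring is oxidised para to one OH (the two free ring positions are equivalent, the position between the hydroxyls is blocked by methyl) to give the 2-hydroxy-1,4-benzoquinone, as known for orcinol and 2-methylresorcinol; no stereocentre.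

Step 3
Reactants: 5 6,6'-(tetradecane-1,14-diyl)bis(2-hydroxy-3-methylcyclohexa-2,5-diene-1,4-dione)
Product: 6 2-hydroxy-6-[14-(5-methoxy-4-methyl-3,6-dioxocyclohexa-1,4-dien-1-yl)tetradecyl]-3-methylcyclohexa-2,5-diene-1,4-dione
Conditions: MeI (1.0 equiv), Ag2O (1.0 equiv), CH2Cl2, rt, dark; chromatography, recovered 5 recycled
Reagents that add atoms: iodomethane, CI
Why: Silver-salt O-alkylation of a vinylogous acid (as for hydroxyquinones such as phthiocol) is clean and regiospecific because each ring has only one OH, which already sits next to the ring methyl as the target requires; with one equivalent the two remote, independent rings give about 1:2:1 diol : mono-ether 6 : bis-ether, so at most about 50 % per pass; no stereocentre.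

Step 4
Reactants: 6 2-hydroxy-6-[14-(5-methoxy-4-methyl-3,6-dioxocyclohexa-1,4-dien-1-yl)tetradecyl]-3-methylcyclohexa-2,5-diene-1,4-dione
Product: 7 5-methoxy-6-methyl-3-[14-(2,3,5,6-tetraacetoxy-4-methylphenyl)tetradecyl]benzene-1,2,4-triyl triacetate
Conditions: Ac2O (solvent), BF3·OEt2 (cat.), rt → 40 °C
Reagents that add atoms: acetic anhydride, CC(=O)OC(C)=O
Why: Thiele–Winter acetoxylation: acid-catalysed 1,4-addition of acetate to each quinone at its only unsubstituted ring carbon (next to the chain), then enolisation and O-acetylation (the free OH of the second ring is acetylated first), as known for methoxy- and hydroxy-toluquinones; the methyl ether is not touched; no stereocentre.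

Step 5
Reactants: 7 5-methoxy-6-methyl-3-[14-(2,3,5,6-tetraacetoxy-4-methylphenyl)tetradecyl]benzene-1,2,4-triyl triacetate
Product: 9 2,5-dihydroxy-3-[14-(2-hydroxy-5-methoxy-4-methyl-3,6-dioxocyclohexa-1,4-dien-1-yl)tetradecyl]-6-methylcyclohexa-2,5-diene-1,4-dione, via leuco heptaol 8 (not isolated)
Conditions: K2CO3 (8 equiv), degassed MeOH, rt, Ar; then O2 (air), rt; 1 M HCl
Reagents that add atoms: none
Why: Base-mediated transesterification removes all seven aryl acetates and the electron-rich hydroxyhydroquinones autoxidise at once to the hydroxy-p-quinones (the para-dihydroxy pair of each ring becomes the quinone, O2 ends as water); the OMe survives because methoxide exchange at the vinylogous ester is degenerate and the product is an unreactive anion until acidification; no stereocentre.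

## Compound list
1 | dimethyl hexadecanedioate | COC(=O)CCCCCCCCCCCCCCC(=O)OC | starting material
2 | 3-methylpentane-2,4-dione | CC(=O)C(C)C(=O)C | starting material
3 | 3,24-dimethylhexacosane-2,4,6,21,23,25-hexaone (enolised, the two CHMe centres are labile and undefined) | CC(=O)C(C)C(=O)CC(=O)CCCCCCCCCCCCCCC(=O)CC(=O)C(C)C(=O)C | intermediate (not isolated)
4 | 5,5'-(tetradecane-1,14-diyl)bis(2-methylbenzene-1,3-diol) | Cc1c(O)cc(CCCCCCCCCCCCCCc2cc(O)c(C)c(O)c2)cc1O | intermediate
5 | 6,6'-(tetradecane-1,14-diyl)bis(2-hydroxy-3-methylcyclohexa-2,5-diene-1,4-dione) | CC1=C(O)C(=O)C(CCCCCCCCCCCCCCC2=CC(=O)C(C)=C(O)C2=O)=CC1=O | intermediate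
6 | 2-hydroxy-6-[14-(5-methoxy-4-methyl-3,6-dioxocyclohexa-1,4-dien-1-yl)tetradecyl]-3-methylcyclohexa-2,5-diene-1,4-dione | COC1=C(C)C(=O)C=C(CCCCCCCCCCCCCCC2=CC(=O)C(C)=C(O)C2=O)C1=O | intermediate
7 | 5-methoxy-6-methyl-3-[14-(2,3,5,6-tetraacetoxy-4-methylphenyl)tetradecyl]benzene-1,2,4-triyl triacetate | COc1c(C)c(OC(C)=O)c(OC(C)=O)c(CCCCCCCCCCCCCCc2c(OC(C)=O)c(OC(C)=O)c(C)c(OC(C)=O)c2OC(C)=O)c1OC(C)=O | intermediate
8 | 3-methyl-6-[14-(2,3,6-trihydroxy-5-methoxy-4-methylphenyl)tetradecyl]benzene-1,2,4,5-tetrol | COc1c(C)c(O)c(O)c(CCCCCCCCCCCCCCc2c(O)c(O)c(C)c(O)c2O)c1O | intermediate (not isolated)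
9 | 2,5-dihydroxy-3-[14-(2-hydroxy-5-methoxy-4-methyl-3,6-dioxocyclohexa-1,4-dien-1-yl)tetradecyl]-6-methylcyclohexa-2,5-diene-1,4-dione (CNP0130251.0, achiral) | COC1=C(C)C(=O)C(O)=C(CCCCCCCCCCCCCCC2=C(O)C(=O)C(C)=C(O)C2=O)C1=O | target

## Step count and risks
Total steps: 5. Longest linear sequence: 5 (1 → 4 → 5 → 6 → 7 → 9).

**Most likely to fail, 1: step 1.** The cyclisation of an unsymmetrical, α-methylated triketone is untested. It can close the wrong way, lose acetyl by retro-Claisen cleavage, or condense between molecules. The fallback sets out from 1 and 2 and comes back at 4. It adds the carboxyl that activates the true tetraketide, so the aldol is regiospecific: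
- The dianion of 2 (LDA, 2 equiv) is carboxylated at its terminal CH3 with dimethyl carbonate to give methyl 4-methyl-3,5-dioxohexanoate F1.
- The trianion of F1 (LDA, 3 equiv) is acylated at its terminal CH3 by both ester groups of 1 to give dimethyl 4,25-dimethyl-3,5,7,22,24,26-hexaoxooctacosanedioate F2.
- Under mild base (K2CO3, aq MeOH, then acid) the doubly activated C2 methylene of each end adds to the C7 ketone and the rings aromatise to dimethyl 6,6'-(tetradecane-1,14-diyl)bis(2,4-dihydroxy-3-methylbenzoate) F3.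
- KOH in ethylene glycol/water at 150 °C saponifies and decarboxylates both β-resorcylates to give 4.

**Most likely to fail, 2: step 3.** The mono-methylation is statistical. It cannot exceed about 50 % per pass and depends on separating 5, 6 and the bis-ether. The fallback sets out from 1 and 2 and comes back at 6. It builds the two rings one after the other and fixes the methyl ether during ring formation:
- 2 with trimethyl orthoformate and cat. TsOH gives (E)-4-methoxy-3-methylpent-3-en-2-one F4.
- Its kinetic α'-lithium enolate (LDA, −78 °C) is acylated by 1 used in fourfold excess (the excess is recovered) to give methyl (E)-20-methoxy-19-methyl-16,18-dioxohenicos-19-enoate F5.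
- NaOMe in refluxing MeOH effects a vinylogous aldol cycloaromatisation (γ-CH3 onto the C16 ketone) to methyl 15-(3-hydroxy-5-methoxy-4-methylphenyl)pentadecanoate F6.
- The ester of F6 is treated as in step 1 with excess dianion of 2 to give 20-(3-hydroxy-5-methoxy-4-methylphenyl)-3-methylicosane-2,4,6-trione F7 (not isolated), which closes in aqueous KOH to 5-[14-(3-hydroxy-5-methoxy-4-methylphenyl)tetradecyl]-2-methylbenzene-1,3-diol F8.
- Fremy's salt oxidises the methoxyphenol ring para to its OH and the resorcinol ring as in step 2, giving 6 directly.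

**Most likely to fail, 3: step 4.** Thiele–Winter acetoxylation can be slow on trisubstituted, donor-substituted quinones, and the acid may attack the vinylogous methyl ester. The fallback sets out from 6 and comes back at 9. It brings the oxygen in as a nucleophile:
- The one free OH of 6 is benzylated (BnBr, Ag2O) to give 2-(benzyloxy)-6-[14-(5-methoxy-4-methyl-3,6-dioxocyclohexa-1,4-dien-1-yl)tetradecyl]-3-methylcyclohexa-2,5-diene-1,4-dione F9, so that both rings are neutral quinones.
- t-BuOOH/DBU in CH2Cl2 at 0 °C epoxidises only the two electron-poor CH=C(alkyl) bonds to give the bis-epoxide 3-(benzyloxy)-1-[14-(3-methoxy-4-methyl-2,5-dioxo-7-oxabicyclo[4.1.0]hept-3-en-1-yl)tetradecyl]-4-methyl-7-oxabicyclo[4.1.0]hept-3-ene-2,5-dione F10.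
- On warming with DBU, F10 opens by E1cB (loss of the epoxide C–H α to the carbonyl) to 2-(benzyloxy)-5-hydroxy-6-[14-(2-hydroxy-5-methoxy-4-methyl-3,6-dioxocyclohexa-1,4-dien-1-yl)tetradecyl]-3-methylcyclohexa-2,5-diene-1,4-dione F11.
- Hydrogenolysis (H2, Pd/C, EtOAc) followed by re-oxidation in air gives 9.

## Further compounds
F1 | step 1 | methyl 4-methyl-3,5-dioxohexanoate | COC(=O)CC(=O)C(C)C(=O)C
F2 | step 1 | dimethyl 4,25-dimethyl-3,5,7,22,24,26-hexaoxooctacosanedioate | COC(=O)CC(=O)C(C)C(=O)CC(=O)CCCCCCCCCCCCCCC(=O)CC(=O)C(C)C(=O)CC(=O)OC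
F3 | step 1 | dimethyl 6,6'-(tetradecane-1,14-diyl)bis(2,4-dihydroxy-3-methylbenzoate) | COC(=O)c1c(O)c(C)c(O)cc1CCCCCCCCCCCCCCc1cc(O)c(C)c(O)c1C(=O)OC
F4 | step 3 | (E)-4-methoxy-3-methylpent-3-en-2-one | CO/C(C)=C(\C)C(C)=O
F5 | step 3 | methyl (E)-20-methoxy-19-methyl-16,18-dioxohenicos-19-enoate | COC(=O)CCCCCCCCCCCCCCC(=O)CC(=O)/C(C)=C(\C)OC
F6 | step 3 | methyl 15-(3-hydroxy-5-methoxy-4-methylphenyl)pentadecanoate | COC(=O)CCCCCCCCCCCCCCc1cc(O)c(C)c(OC)c1
F7 | step 3 | 20-(3-hydroxy-5-methoxy-4-methylphenyl)-3-methylicosane-2,4,6-trione | COc1cc(CCCCCCCCCCCCCCC(=O)CC(=O)C(C)C(=O)C)cc(O)c1C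
F8 | step 3 | 5-[14-(3-hydroxy-5-methoxy-4-methylphenyl)tetradecyl]-2-methylbenzene-1,3-diol | COc1cc(CCCCCCCCCCCCCCc2cc(O)c(C)c(O)c2)cc(O)c1C
F9 | step 4 | 2-(benzyloxy)-6-[14-(5-methoxy-4-methyl-3,6-dioxocyclohexa-1,4-dien-1-yl)tetradecyl]-3-methylcyclohexa-2,5-diene-1,4-dione | COC1=C(C)C(=O)C=C(CCCCCCCCCCCCCCC2=CC(=O)C(C)=C(OCc3ccccc3)C2=O)C1=O
F10 | step 4 | 3-(benzyloxy)-1-[14-(3-methoxy-4-methyl-2,5-dioxo-7-oxabicyclo[4.1.0]hept-3-en-1-yl)tetradecyl]-4-methyl-7-oxabicyclo[4.1.0]hept-3-ene-2,5-dione (mixture of stereoisomers) | COC1=C(C)C(=O)C2OC2(CCCCCCCCCCCCCCC23OC2C(=O)C(C)=C(OCc2ccccc2)C3=O)C1=O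
F11 | step 4 | 2-(benzyloxy)-5-hydroxy-6-[14-(2-hydroxy-5-methoxy-4-methyl-3,6-dioxocyclohexa-1,4-dien-1-yl)tetradecyl]-3-methylcyclohexa-2,5-diene-1,4-dione | COC1=C(C)C(=O)C(O)=C(CCCCCCCCCCCCCCC2=C(O)C(=O)C(C)=C(OCc3ccccc3)C2=O)C1=O
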